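**Plan**

1. Numbering (daucane): C1 ring-fusion carbon with CH3, C2/C3 CH2, C4 isopropyl carbinol, C5 ring-fusion CH, C6 CH–O–aroyl, C7 C=O, C8 C(OH)CH3 (its methyl carbon is C14), C9 CHOH, C10 CH2; α is the face of H5, β that of the C1 methyl.
2. Cuts, in retrosynthetic order: O–benzyl; the C8–O/C9–O pair (back to a C8=C9 enone); the C7 carbonyl (back to an allylic CH2); the C6–O acyl bond; then C6–C7, which opens the seven-membered ring C1–C10–C9–C8–C7–C6–C5; then C4–isopropyl, C5–C6 and C1–C10 on the cyclopentane.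
3. Enabling feature: C6 is a carbinol carbon next to C5 and C7–C8(C14)–C9 is a 2-methylallyl unit, so C6–C7 is the bond between an aldehyde carbon and the CH2 end of a 1,1-disubstituted alkene.
4. Forward: the five-membered ring is that of 3-methylcyclopent-2-enone; the butenyl chain, C6 and the isopropyl group are attached in that order; the seven-membered ring then closes by a carbonyl-ene reaction, followed by alkene shift, esterification, C7 oxidation and dihydroxylation.
5. Stereochemistry: C1 from the chiral copper catalyst; C5 by enolate attack anti to the chain; C4 by addition anti to C6; C6 from the aldehyde face in the ene step; C8 and C9 by osmylation anti to the C1 methyl.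

Key step: step 7

Assumption: the copper–carbene catalyst of step 1 is used as the ligand enantiomer that delivers the (S)-configured quaternary carbon.

**Route**

Step 1
Reactants: 1 3-methylcyclopent-2-en-1-one; 2 4-bromo-2-methylbut-1-ene
Product: 5 trimethyl{[(3S)-3-methyl-3-(3-methylbut-3-en-1-yl)cyclopent-1-en-1-yl]oxy}silane, via Grignard reagent 3 (not isolated), via magnesium enolate 4 (not isolated)
Conditions: Mg, Et2O; then 1, Cu(OTf)2 (3 mol %), chiral hydroxyalkyl imidazolinium salt (carbene precursor, 4 mol %), Et2O, −30 °C; then Me3SiCl, Et3N, HMPA, −30 °C → rt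
Reagents that add atoms: chlorotrimethylsilane, C[Si](C)(C)Cl
Why: Copper-catalysed asymmetric conjugate addition of a Grignard reagent to a β-substituted cycloalkenone with a chiral N-heterocyclic carbene ligand creates the quaternary C1 with the configuration dictated by the ligand enantiomer, and the regiodefined magnesium enolate is stored by O-silylation.

Step 2
Reactants: 5 trimethyl{[(3S)-3-methyl-3-(3-methylbut-3-en-1-yl)cyclopent-1-en-1-yl]oxy}silane
Product: 6 (2S,3S)-2-(hydroxymethyl)-3-methyl-3-(3-methylbut-3-en-1-yl)cyclopentan-1-one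
Conditions: aq. HCHO, Sc(OTf)3 (5 mol %), THF/H2O, rt
Reagents that add atoms: formaldehyde, C=O
Why: Lewis-acid-catalysed aqueous Mukaiyama aldol hydroxymethylation places C6 on the enol ether carbon next to the quaternary centre, the electrophile approaching anti to the longer butenyl chain so that CH2OH ends cis to the C1 methyl, which is also the arrangement expected on equilibration of this epimerisable centre, and the minor epimer is to be removed by chromatography.

Step 3
Reactants: 6 (2S,3S)-2-(hydroxymethyl)-3-methyl-3-(3-methylbut-3-en-1-yl)cyclopentan-1-one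
Product: 7 (2S,3S)-3-methyl-3-(3-methylbut-3-en-1-yl)-2-{[(triethylsilyl)oxy]methyl}cyclopentan-1-one
Conditions: Et3SiCl, imidazole, CH2Cl2, 0 °C
Reagents that add atoms: chlorotriethylsilane, CC[Si](CC)(CC)Cl
Why: Standard silylation of the primary alcohol blocks retro-aldol loss of formaldehyde and chelation in the following carbonyl addition.

Step 4
Reactants: 7 (2S,3S)-3-methyl-3-(3-methylbut-3-en-1-yl)-2-{[(triethylsilyl)oxy]methyl}cyclopentan-1-one; 8 isopropylmagnesium chloride
Product: 10 (1R,2S,3S)-3-methyl-3-(3-methylbut-3-en-1-yl)-1-(propan-2-yl)-2-{[(triethylsilyl)oxy]methyl}cyclopentan-1-ol, via dichloro(isopropyl)cerium 9 (not isolated)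
Conditions: CeCl3 (anhydrous), 8, THF, −78 °C; then 7, −78 °C; aq. NH4Cl
Reagents that add atoms: none
Why: Organocerium 1,2-addition suppresses enolisation and β-hydride reduction of the hindered ketone, and the isopropyl group enters anti to the adjacent CH2OSiEt3 substituent, which sets C4 with its hydroxyl cis to C6.

Step 5
Reactants: 10 (1R,2S,3S)-3-methyl-3-(3-methylbut-3-en-1-yl)-1-(propan-2-yl)-2-{[(triethylsilyl)oxy]methyl}cyclopentan-1-ol
Product: 11 bis(triethylsilyl) ether of (1R,2S,3S)-2-(hydroxymethyl)-3-methyl-3-(3-methylbut-3-en-1-yl)-1-(propan-2-yl)cyclopentan-1-ol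
Conditions: Et3SiOTf, 2,6-lutidine, CH2Cl2, −78 → 0 °C
Reagents that add atoms: triethylsilyl trifluoromethanesulfonate, CC[Si](CC)(CC)OS(=O)(=O)C(F)(F)F
Why: A silyl triflate with 2,6-lutidine silylates the hindered tertiary alcohol so that the later β-oxygenated aldehyde cannot undergo retro-aldol cleavage or bind the Lewis acid through a free hydroxyl.

Step 6
Reactants: 11 bis(triethylsilyl) ether of (1R,2S,3S)-2-(hydroxymethyl)-3-methyl-3-(3-methylbut-3-en-1-yl)-1-(propan-2-yl)cyclopentan-1-ol
Product: 13 (1R,2R,5S)-5-methyl-5-(3-methylbut-3-en-1-yl)-2-(propan-2-yl)-2-[(triethylsilyl)oxy]cyclopentane-1-carbaldehyde, via alkoxydimethylsulfonium chloride 12 (not isolated)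
Conditions: (COCl)2, DMSO, CH2Cl2, −78 → −40 °C; then Et3N, −78 °C → rt
Reagents that add atoms: none
Why: Under Swern conditions a primary triethylsilyl ether is cleaved by the chlorosulfonium reagent and oxidised directly to the aldehyde while the tertiary silyl ether is untouched, and C5, now epimerisable, already has its preferred configuration with CHO trans to the isopropyl group and to the butenyl chain.

Step 7
Reactants: 13 (1R,2R,5S)-5-methyl-5-(3-methylbut-3-en-1-yl)-2-(propan-2-yl)-2-[(triethylsilyl)oxy]cyclopentane-1-carbaldehyde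
Product: 14 4β-(triethylsilyloxy)-5αH-dauc-8(14)-en-6α-ol
Conditions: Me2AlCl (2 equiv), CH2Cl2, −78 → −20 °C; aq. NaHCO3
Reagents that add atoms: none
Why: Me2AlCl binds the aldehyde oxygen, the CH2 terminus C7 of the 1,1-disubstituted alkene attacks C6, and a hydrogen of the C8 methyl group passes to oxygen while aluminium loses methane, so that C14 becomes an exocyclic methylene. This is an intramolecular carbonyl-ene reaction of type 2 (enophile tethered to the central ene carbon), the class that gives 3-methylenecycloalkanols with six- to eight-membered rings under alkylaluminium halides. The seven-membered ring closes exo with respect to the carbonyl and endo with respect to the alkene (7-endo-trig), and the trans arrangement of CHO and chain on the cyclopentane carries over into the trans ring fusion. The new C6 centre is controlled by the cyclopentane: with C7 approaching between H5 and C1, the aluminium-bound oxygen takes the open sector anti to C1 (pseudo-equatorial, α), and only the aldehyde hydrogen points into the niche between the β-methyl on C1 and the β-silyloxy group on C4. The step needs face selectivity at the aldehyde only, because the final position of the alkene is settled in step 9, and Me2AlCl as combined Lewis acid and proton scavenger spares the tertiary silyl ether and suppresses cationic rearrangement.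

Step 8
Reactants: 14 4β-(triethylsilyloxy)-5αH-dauc-8(14)-en-6α-ol
Product: 15 5αH-dauc-8(14)-ene-4β,6α-diol
Conditions: Bu4NF, THF, rt → 40 °C
Reagents that add atoms: none
Why: Fluoride cleavage of the silyl ether frees the tertiary hydroxyl, which needs no protection from here on, and removes the possibility of silyl migration to O6 under the basic conditions of the next step.

Step 9
Reactants: 15 5αH-dauc-8(14)-ene-4β,6α-diol
Product: 16 5αH-dauc-8-ene-4β,6α-diol
Conditions: KOtBu, DMSO, 60 °C; then H2O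
Reagents that add atoms: none
Why: Base-mediated alkene isomerisation through an allyl anion converts the exocyclic methylene into the thermodynamically favoured trisubstituted ring alkene, and abstraction at C9 and not at C7, which lies next to the C6 alkoxide, should place it at C8=C9.

Step 10
Reactants: 16 5αH-dauc-8-ene-4β,6α-diol; 17 4-(benzyloxy)benzoic acid
Product: 19 4β-hydroxy-5αH-dauc-8-en-6α-yl 4-(benzyloxy)benzoate, via mixed anhydride 18 (not isolated)
Conditions: 17, 2,4,6-Cl3C6H2COCl, Et3N, THF, rt; then 16, DMAP, toluene, rt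
Reagents that add atoms: none
Why: Yamaguchi esterification acylates the secondary C6 hydroxyl with retention of configuration while the tertiary C4 hydroxyl does not react.

Step 11
Reactants: 19 4β-hydroxy-5αH-dauc-8-en-6α-yl 4-(benzyloxy)benzoate
Product: 20 4β,7-dihydroxy-5αH-dauc-8-en-6α-yl 4-(benzyloxy)benzoate (C7 epimers)
Conditions: SeO2 (0.5 equiv), t-BuOOH, CH2Cl2, rt
Reagents that add atoms: selenium dioxide, O=[Se]=O; tert-butyl hydroperoxide, CC(C)(C)OO
Why: Selenium dioxide allylic hydroxylation (ene reaction at C9 followed by [2,3]-sigmatropic shift) oxidises the ring CH2 attached to the more substituted alkene carbon, that is C7 and not C10, and the configuration created at C7 is of no consequence.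

Step 12
Reactants: 20 4β,7-dihydroxy-5αH-dauc-8-en-6α-yl 4-(benzyloxy)benzoate (C7 epimers)
Product: 21 4β-hydroxy-7-oxo-5αH-dauc-8-en-6α-yl 4-(benzyloxy)benzoate
Conditions: Dess–Martin periodinane, CH2Cl2, 0 °C → rt
Reagents that add atoms: none
Why: Dess–Martin oxidation of the allylic alcohol under non-basic conditions gives the enone without epimerising C6 or shifting the aroyl group.

Step 13
Reactants: 21 4β-hydroxy-7-oxo-5αH-dauc-8-en-6α-yl 4-(benzyloxy)benzoate
Product: 22 4β,8α,9α-trihydroxy-7-oxo-5αH-daucan-6α-yl 4-(benzyloxy)benzoate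
Conditions: OsO4 (5 mol %), N-methylmorpholine N-oxide, citric acid, t-BuOH/H2O, rt
Reagents that add atoms: osmium tetroxide, O=[Os](=O)(=O)=O; N-methylmorpholine N-oxide, C[N+]1([O-])CCOCC1; water, O
Why: Catalytic Upjohn syn-dihydroxylation, with citric acid to speed turnover on the electron-poor alkene, adds to C8=C9 from the α face, opposite the axial C1 methyl that shields the β face at C9, which sets both C8 and C9.

Step 14
Reactants: 22 4β,8α,9α-trihydroxy-7-oxo-5αH-daucan-6α-yl 4-(benzyloxy)benzoate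
Product: 23 4β,8α,9α-trihydroxy-7-oxo-5αH-daucan-6α-yl 4-hydroxybenzoate (CNP0241001.1)
Conditions: H2 (1 atm), Pd/C, EtOAc, rt
Reagents that add atoms: none
Why: Hydrogenolysis of the benzyl aryl ether over palladium on carbon releases the phenol and leaves ketone, ester and alcohols untouched.

**Compound list**

1 | 3-methylcyclopent-2-en-1-one | CC1=CC(=O)CC1 | starting material
2 | 4-bromo-2-methylbut-1-ene | CC(=C)CCBr | starting material
3 | (3-methylbut-3-en-1-yl)magnesium bromide | CC(=C)CC[Mg]Br | intermediate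
4 | bromomagnesium (3S)-3-methyl-3-(3-methylbut-3-en-1-yl)cyclopent-1-en-1-olate | CC(=C)CC[C@@]1(C)CCC(O[Mg]Br)=C1 | intermediate
5 | trimethyl{[(3S)-3-methyl-3-(3-methylbut-3-en-1-yl)cyclopent-1-en-1-yl]oxy}silane | C[Si](C)(C)OC1=C[C@@](C)(CCC(C)=C)CC1 | intermediate
6 | (2S,3S)-2-(hydroxymethyl)-3-methyl-3-(3-methylbut-3-en-1-yl)cyclopentan-1-one | O=C1CC[C@](C)(CCC(C)=C)[C@H]1CO | intermediate
7 | (2S,3S)-3-methyl-3-(3-methylbut-3-en-1-yl)-2-{[(triethylsilyl)oxy]methyl}cyclopentan-1-one | O=C1CC[C@](C)(CCC(C)=C)[C@H]1CO[Si](CC)(CC)CC | intermediate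
8 | isopropylmagnesium chloride | CC(C)[Mg]Cl | starting material
9 | dichloro(isopropyl)cerium | CC(C)[Ce](Cl)Cl | intermediate
10 | (1R,2S,3S)-3-methyl-3-(3-methylbut-3-en-1-yl)-1-(propan-2-yl)-2-{[(triethylsilyl)oxy]methyl}cyclopentan-1-ol | CC(C)[C@]1(O)CC[C@](C)(CCC(C)=C)[C@H]1CO[Si](CC)(CC)CC | intermediate
11 | bis(triethylsilyl) ether of (1R,2S,3S)-2-(hydroxymethyl)-3-methyl-3-(3-methylbut-3-en-1-yl)-1-(propan-2-yl)cyclopentan-1-ol | CC(C)[C@]1(O[Si](CC)(CC)CC)CC[C@](C)(CCC(C)=C)[C@H]1CO[Si](CC)(CC)CC | intermediate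
12 | alkoxydimethylsulfonium chloride from the primary oxygen of 11 (tertiary silyl ether retained) | CC(C)[C@]1(O[Si](CC)(CC)CC)CC[C@](C)(CCC(C)=C)[C@H]1CO[S+](C)C.[Cl-] | intermediate
13 | (1R,2R,5S)-5-methyl-5-(3-methylbut-3-en-1-yl)-2-(propan-2-yl)-2-[(triethylsilyl)oxy]cyclopentane-1-carbaldehyde | CC(C)[C@]1(O[Si](CC)(CC)CC)CC[C@](C)(CCC(C)=C)[C@H]1C=O | intermediate
14 | 4β-(triethylsilyloxy)-5αH-dauc-8(14)-en-6α-ol | CC(C)[C@]1(O[Si](CC)(CC)CC)CC[C@]2(C)CCC(=C)C[C@H](O)[C@H]21 | intermediate
15 | 5αH-dauc-8(14)-ene-4β,6α-diol | CC(C)[C@]1(O)CC[C@]2(C)CCC(=C)C[C@H](O)[C@H]21 | intermediate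
16 | 5αH-dauc-8-ene-4β,6α-diol | CC(C)[C@]1(O)CC[C@]2(C)CC=C(C)C[C@H](O)[C@H]21 | intermediate
17 | 4-(benzyloxy)benzoic acid | OC(=O)c1ccc(OCc2ccccc2)cc1 | starting material
18 | 4-(benzyloxy)benzoic 2,4,6-trichlorobenzoic anhydride | O=C(OC(=O)c1c(Cl)cc(Cl)cc1Cl)c1ccc(OCc2ccccc2)cc1 | intermediate
19 | 4β-hydroxy-5αH-dauc-8-en-6α-yl 4-(benzyloxy)benzoate | CC(C)[C@]1(O)CC[C@]2(C)CC=C(C)C[C@H](OC(=O)c3ccc(OCc4ccccc4)cc3)[C@H]21 | intermediate
20 | 4β,7-dihydroxy-5αH-dauc-8-en-6α-yl 4-(benzyloxy)benzoate (C7 epimers) | CC(C)[C@]1(O)CC[C@]2(C)CC=C(C)C(O)[C@H](OC(=O)c3ccc(OCc4ccccc4)cc3)[C@H]21 | intermediate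
21 | 4β-hydroxy-7-oxo-5αH-dauc-8-en-6α-yl 4-(benzyloxy)benzoate | CC(C)[C@]1(O)CC[C@]2(C)CC=C(C)C(=O)[C@H](OC(=O)c3ccc(OCc4ccccc4)cc3)[C@H]21 | intermediate
22 | 4β,8α,9α-trihydroxy-7-oxo-5αH-daucan-6α-yl 4-(benzyloxy)benzoate | CC(C)[C@]1(O)CC[C@]2(C)C[C@H](O)[C@](C)(O)C(=O)[C@H](OC(=O)c3ccc(OCc4ccccc4)cc3)[C@H]21 | intermediate
23 | 4β,8α,9α-trihydroxy-7-oxo-5αH-daucan-6α-yl 4-hydroxybenzoate | CC(C)[C@]1(O)CC[C@]2(C)C[C@H](O)[C@](C)(O)C(=O)[C@H](OC(=O)c3ccc(O)cc3)[C@H]21 | target

**Count and risks**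

Total step count: 14. Longest linear sequence: 14 steps, from 1 to 23.

Steps most likely to fail:

Step 7. The alkene may attack the other face of the aluminium-bound aldehyde and so invert C6, and the C8 cation of a stepwise pathway may be captured by chloride. The fallback gives up facial control in the ring closure and sets C6 by an invertive esterification. It sets out from aldehyde 13: the 6β-alcohol 4β-(triethylsilyloxy)-5αH-dauc-8(14)-en-6β-ol F1 is desilylated with Bu4NF to 5αH-dauc-8(14)-ene-4β,6β-diol F2, isomerised with KOtBu in DMSO to 5αH-dauc-8-ene-4β,6β-diol F3, and coupled with acid 17 under Mitsunobu conditions (PPh3, diisopropyl azodicarboxylate, toluene). SN2 displacement at C6 then delivers the 6α-ester, and the route is rejoined at 19.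

Step 9. Proton abstraction may also occur at C7, or the alkenes may equilibrate further, so that the C7=C8 isomer accompanies the wanted one. The fallback replaces base equilibration by a regiospecific reductive allylic transposition. It sets out from diol 15: Yamaguchi esterification with 17 gives 4β-hydroxy-5αH-dauc-8(14)-en-6α-yl 4-(benzyloxy)benzoate F4. SeO2 with t-BuOOH then hydroxylates the ring allylic position remote from the acyloxy-bearing carbon to give 4β,9-dihydroxy-5αH-dauc-8(14)-en-6α-yl 4-(benzyloxy)benzoate F5 (C9 configuration immaterial). Mitsunobu reaction with 2-nitrobenzenesulfonylhydrazide (PPh3, diethyl azodicarboxylate, THF, −30 °C) gives the N-allyl sulfonylhydrazine F6, which on warming loses sulfinic acid to the allylic diazene F7. Sigmatropic loss of N2 moves the double bond to C8=C9 while C14 becomes the methyl group, and the route is rejoined at 19.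

Step 11. Hydrogen abstraction may take place at the C8 methyl group instead of C7, the reaction next to the acyloxy-bearing carbon may be slow, and over-oxidation may occur. The fallback installs the C7 oxygen by enolate oxidation through a C6 ketone and moves the alkene into the ring only when the C7 ketone is in place. It sets out from alcohol 14:
- Dess–Martin oxidation gives 4β-(triethylsilyloxy)-5αH-dauc-8(14)-en-6-one F8.
- KN(SiMe3)2 in THF at −78 °C removes the doubly activated C7 proton to give the potassium dienolate F9.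
- 2-(Phenylsulfonyl)-3-phenyloxaziridine hydroxylates it at C7 to 7-hydroxy-4β-(triethylsilyloxy)-5αH-dauc-8(14)-en-6-one F10.
- NaBH4 in MeOH, attacking the open α face, gives 4β-(triethylsilyloxy)-5αH-dauc-8(14)-ene-6β,7-diol F11.
- MnO2 oxidises only the allylic C7 hydroxyl to 6β-hydroxy-4β-(triethylsilyloxy)-5αH-dauc-8(14)-en-7-one F12.
- Mitsunobu coupling with 17 (PPh3, diisopropyl azodicarboxylate) inverts C6 to give 7-oxo-4β-(triethylsilyloxy)-5αH-dauc-8(14)-en-6α-yl 4-(benzyloxy)benzoate F13.
- RhCl3·3H2O in EtOH moves the exocyclic alkene into conjugation to give 7-oxo-4β-(triethylsilyloxy)-5αH-dauc-8-en-6α-yl 4-(benzyloxy)benzoate F14.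
- HF·pyridine in THF removes the silyl group, and the route is rejoined at 21.

Further compounds
F1 | step 7 | 4β-(triethylsilyloxy)-5αH-dauc-8(14)-en-6β-ol | CC(C)[C@]1(O[Si](CC)(CC)CC)CC[C@]2(C)CCC(=C)C[C@@H](O)[C@H]21
F2 | step 7 | 5αH-dauc-8(14)-ene-4β,6β-diol | CC(C)[C@]1(O)CC[C@]2(C)CCC(=C)C[C@@H](O)[C@H]21
F3 | step 7 | 5αH-dauc-8-ene-4β,6β-diol | CC(C)[C@]1(O)CC[C@]2(C)CC=C(C)C[C@@H](O)[C@H]21
F4 | step 9 | 4β-hydroxy-5αH-dauc-8(14)-en-6α-yl 4-(benzyloxy)benzoate | CC(C)[C@]1(O)CC[C@]2(C)CCC(=C)C[C@H](OC(=O)c3ccc(OCc4ccccc4)cc3)[C@H]21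
F5 | step 9 | 4β,9-dihydroxy-5αH-dauc-8(14)-en-6α-yl 4-(benzyloxy)benzoate | CC(C)[C@]1(O)CC[C@]2(C)CC(O)C(=C)C[C@H](OC(=O)c3ccc(OCc4ccccc4)cc3)[C@H]21
F6 | step 9 | N-allyl-N-(2-nitrobenzenesulfonyl)hydrazine at C9 of F5 | CC(C)[C@]1(O)CC[C@]2(C)CC(N(N)S(=O)(=O)c5ccccc5[N+](=O)[O-])C(=C)C[C@H](OC(=O)c3ccc(OCc4ccccc4)cc3)[C@H]21
F7 | step 9 | allylic diazene at C9 | CC(C)[C@]1(O)CC[C@]2(C)CC(N=N)C(=C)C[C@H](OC(=O)c3ccc(OCc4ccccc4)cc3)[C@H]21
F8 | step 11 | 4β-(triethylsilyloxy)-5αH-dauc-8(14)-en-6-one | CC(C)[C@]1(O[Si](CC)(CC)CC)CC[C@]2(C)CCC(=C)CC(=O)[C@H]21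
F9 | step 11 | potassium 4β-(triethylsilyloxy)-5αH-dauca-6,8(14)-dien-6-olate | CC(C)[C@]1(O[Si](CC)(CC)CC)CC[C@]2(C)CCC(=C)C=C([O-])[C@H]21.[K+]
F10 | step 11 | 7-hydroxy-4β-(triethylsilyloxy)-5αH-dauc-8(14)-en-6-one | CC(C)[C@]1(O[Si](CC)(CC)CC)CC[C@]2(C)CCC(=C)C(O)C(=O)[C@H]21
F11 | step 11 | 4β-(triethylsilyloxy)-5αH-dauc-8(14)-ene-6β,7-diol | CC(C)[C@]1(O[Si](CC)(CC)CC)CC[C@]2(C)CCC(=C)C(O)[C@@H](O)[C@H]21
F12 | step 11 | 6β-hydroxy-4β-(triethylsilyloxy)-5αH-dauc-8(14)-en-7-one | CC(C)[C@]1(O[Si](CC)(CC)CC)CC[C@]2(C)CCC(=C)C(=O)[C@@H](O)[C@H]21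
F13 | step 11 | 7-oxo-4β-(triethylsilyloxy)-5αH-dauc-8(14)-en-6α-yl 4-(benzyloxy)benzoate | CC(C)[C@]1(O[Si](CC)(CC)CC)CC[C@]2(C)CCC(=C)C(=O)[C@H](OC(=O)c3ccc(OCc4ccccc4)cc3)[C@H]21
F14 | step 11 | 7-oxo-4β-(triethylsilyloxy)-5αH-dauc-8-en-6α-yl 4-(benzyloxy)benzoate | CC(C)[C@]1(O[Si](CC)(CC)CC)CC[C@]2(C)CC=C(C)C(=O)[C@H](OC(=O)c3ccc(OCc4ccccc4)cc3)[C@H]21
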